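The earlier runs and the new flask are simulated on assumed constants.

- A small charge of free catalyst, 13.6 % of the starting material, went round through catalyst intermediates A, B and C, and target left at the last step of that round.

the same everywhere: starting material 0.011 M
- theta: coupling partner 0.033 M; free catalyst 1.5 mM; the very flask that is asked about, followed so far
- beta: coupling partner 0.033 M; free catalyst 2.2 mM; run made earlier
- flask: coupling partner 0.0330 M; free catalyst 1.5 mM; time 4.0 h

- theta (time / min: target / %, starting material / %): 30.0: 8, 85; 60.0: 19, 71; 90.0: 28, 62; 120: 36, 52
- beta (time / h: target / %, starting material / %): 0.333: 5, 82; 0.667: 17, 71; 1.50: 40, 49; 4.00: 76, 9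

(standard deviation of a reading: 1.5 percentage points)

1. amount of target in percent of the starting material charged, at 25 min, 80 min, 2.5 h and 4.0 h

- in percentages every species weighs as the starting material in it: one side product counts as two
- reactions considered so far: catalyst intermediate B <-> released group + catalyst intermediate C; starting material + target -> side product; starting material + free catalyst -> catalyst intermediate A; coupling partner + catalyst intermediate A -> catalyst intermediate B; catalyst intermediate C -> free catalyst + target

- The theta flask and the beta run had the same starting material and coupling partner charges, so I folded their difference into the clock ratio s, the catalyst charge of the flask over that of the beta run, 0.682.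
- In words, s said that if the rate of the round went with the catalyst charge, the flask at time t would match the beta run at time s·t.
- I tested this on the readings. The beta reading at 0.667 h belonged to flask time 58.7 min, and the flask read 19 % at 60.0 min against 17 % in the beta run, a gap of 2 percentage points.
- The step starting material + target → side product contains no catalyst, so s says nothing about that step.
- By my own reckoning, 4.0 h in the flask became 2.73 h on the beta clock, and a straight chord between the beta readings at 1.50 h and 4.00 h gave 57.7 %.
- The forecast gave 6 %, 25 %, 44 % and 60 %. It reached its last two values on the same ground as my reckoning, "Theta time therefore maps onto beta time ×0.68", and gave its first two as interpolated. Its last value stood higher than my chord, since it followed a bending curve.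

    catalyst intermediate B ⇌ released group + catalyst intermediate C (K = 1.10 M, k = 0.00110 s⁻¹)
    starting material + target → side product (k = 0.00330 M⁻¹ s⁻¹)
    starting material + free catalyst → catalyst intermediate A (k = 0.110 M⁻¹ s⁻¹)
    coupling partner + catalyst intermediate A → catalyst intermediate B (k = 0.340 M⁻¹ s⁻¹)
    catalyst intermediate C → free catalyst + target (k = 0.00820 s⁻¹)

- The flask gave 6.18 %, 25.4 %, 44.6 % and 61.7 %, the last 1.7 points above the forecast. The beta reading of 40 % at 1.50 h mapped by s to flask time 2.20 h, and the flask held 37.1 % at 2.00 h and 44.6 % at 2.5 h, on either side of it. Catalyst intermediate C had a half-life of 1.4 min by its release step alone, far shorter than the 1.5 h half-life of starting material against capture by free catalyst at 4.00 h. At 2.00 h catalyst intermediate C held 4.62 % of the catalyst, while free catalyst held 57.4 %.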